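The route rests on making the resorcinol ring of unit 1 (C3a, C4, C5, C6, C7, C7a; benzofuran numbering, unit 2 primed) last, by a Danheiser benzannulation. The step exploits the 1,2,3,5 pattern of that ring: C3a, which bears C3, lies between the oxygenated C4 and C7a, and the styryl group sits at C6. A 3-styrylcyclobutenone and a siloxyalkyne whose propargylic carbon is C3, already carrying unit 2 and the syn silylated C2 carbinol, give this arene in one operation (bonds C3a–C7a, C4–C5, C7–C7a). Unit 2 is built first by the same sequence; phenols travel as benzyl ethers, so the end is desilylation, Mitsunobu closure and BCl3 debenzylation.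

Key step: step 25

Remark on the chemistry: all phenols are carried as benzyl ethers, because cleavage with BCl3 and pentamethylbenzene at −78 °C is milder towards the benzylic C2–O bonds of the two dihydrobenzofurans and the stilbene than a late cleavage of methyl ethers with BBr3.
Abbreviations in names: ArU = (2S,3S)-4-(benzyloxy)-2-[4-(benzyloxy)phenyl]-3-[3,5-bis(benzyloxy)phenyl]-2,3-dihydro-1-benzofuran-6-yl; TBS = tert-butyldimethylsilyl; TIPS = triisopropylsilyl.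

Step 1
Reactants: 1 methyl 3,5-dihydroxyphenylacetate
Product: 3 3,5-bis(benzyloxy)phenylacetic acid, via methyl 3,5-bis(benzyloxy)phenylacetate 2 (not isolated)
Conditions: BnBr, K2CO3, DMF, rt; then aq. NaOH, MeOH, 50 °C; HCl work-up
Reagents that add atoms: benzyl bromide, BrCc1ccccc1; sodium hydroxide, [Na+].[OH-]
Why: Williamson O-benzylation of both phenols followed by saponification of the methyl ester in the same flask is routine, and no stereocentre is involved.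

Step 2
Reactants: 3 3,5-bis(benzyloxy)phenylacetic acid; 4 (R)-4-benzyl-1,3-oxazolidin-2-one
Product: 6 (R)-4-benzyl-3-{[3,5-bis(benzyloxy)phenyl]acetyl}-1,3-oxazolidin-2-one, via mixed pivalic anhydride 5 (not isolated)
Conditions: PivCl, Et3N, THF, −20 °C; then 4, LiCl, rt
Reagents that add atoms: none
Why: N-acylation of the Evans auxiliary through the mixed pivalic anhydride with LiCl activation is standard for arylacetic acids and avoids ketene formation from an acid chloride.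

Step 3
Reactants: 6 (R)-4-benzyl-3-{[3,5-bis(benzyloxy)phenyl]acetyl}-1,3-oxazolidin-2-one; 7 4-(benzyloxy)benzaldehyde
Product: 9 (R)-4-benzyl-3-{(2R,3R)-2-[3,5-bis(benzyloxy)phenyl]-3-[4-(benzyloxy)phenyl]-3-hydroxypropanoyl}-1,3-oxazolidin-2-one, via dibutylboron Z-enolate 8 (not isolated)
Conditions: Bu2BOTf, i-Pr2NEt, CH2Cl2, −78 → 0 °C; then 7, −78 → 0 °C; H2O2, MeOH, pH 7 buffer
Reagents that add atoms: none
Why: Evans syn-aldol reaction, in which the Z-boron enolate reacts through a Zimmerman–Traxler chair on the face opposite the benzyl group of the auxiliary, so both new stereocentres are set as the (2R,3R) syn pair.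

Step 4
Reactants: 9 syn-aldol adduct
Product: 10 (R)-4-benzyl-3-{(2R,3R)-2-[3,5-bis(benzyloxy)phenyl]-3-[4-(benzyloxy)phenyl]-3-(TBS-oxy)propanoyl}-1,3-oxazolidin-2-one
Conditions: TBSOTf, 2,6-lutidine, CH2Cl2, −78 → 0 °C
Reagents that add atoms: tert-butyldimethylsilyl triflate, CC(C)(C)[Si](C)(C)OS(=O)(=O)C(F)(F)F
Why: Silylation of the secondary aldol hydroxyl with the silyl triflate is fast at low temperature and blocks retro-aldol cleavage in the later hydride and base steps.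

Step 5
Reactants: 10 silylated aldol adduct
Product: 11 (2S,3R)-2-[3,5-bis(benzyloxy)phenyl]-3-[4-(benzyloxy)phenyl]-3-(TBS-oxy)propan-1-ol
Conditions: LiBH4, MeOH (1 equiv), THF, 0 °C
Reagents that add atoms: none
Why: Reductive cleavage of the N-acyl oxazolidinone by LiBH4 occurs at the exocyclic carbonyl and gives the primary alcohol without touching the α-aryl stereocentre (the descriptor changes only through priorities).

Step 6
Reactants: 11 primary alcohol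
Product: 12 (2R,3R)-2-[3,5-bis(benzyloxy)phenyl]-3-[4-(benzyloxy)phenyl]-3-(TBS-oxy)propanal
Conditions: Dess–Martin periodinane, NaHCO3, CH2Cl2, 0 °C
Reagents that add atoms: none
Why: Dess–Martin oxidation under buffered, non-basic conditions gives the α-aryl aldehyde without enolisation, and the crude aldehyde is used at once.

Step 7
Reactants: 12 aldehyde
Product: 13 tert-butyl{[(1R,2R)-2-[3,5-bis(benzyloxy)phenyl]-1-[4-(benzyloxy)phenyl]-4,4-dibromobut-3-en-1-yl]oxy}dimethylsilane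
Conditions: CBr4, PPh3, Zn, CH2Cl2, rt; then 12, 0 °C
Reagents that add atoms: carbon tetrabromide, BrC(Br)(Br)Br
Why: First stage of the Corey–Fuchs reaction, a Wittig-type dibromo-olefination with the preformed ylide under neutral conditions that should not epimerise the α-aryl aldehyde.

Step 8
Reactants: 13 dibromo-olefin
Product: 16 tert-butyl{[(1R,2S)-2-[3,5-bis(benzyloxy)phenyl]-1-[4-(benzyloxy)phenyl]-4-(TIPS-oxy)but-3-yn-1-yl]oxy}dimethylsilane, via lithium acetylide 14 (not isolated), via lithium ynolate 15 (not isolated)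
Conditions: n-BuLi (2.1 equiv), THF, −78 °C; LiOOt-Bu (from t-BuOOH, LiN(SiMe3)2), −78 → 0 °C; TIPSOTf, −78 °C
Reagents that add atoms: lithium tert-butyl peroxide, [Li]OOC(C)(C)C; triisopropylsilyl triflate, CC(C)[Si](C(C)C)(C(C)C)OS(=O)(=O)C(F)(F)F
Why: Second stage of the Corey–Fuchs reaction (bromine–lithium exchange, carbenoid rearrangement, deprotonation) gives the lithium acetylide, which is oxidised to the ynolate by oxygen transfer from the lithium peroxide and O-silylated by the bulky silyl triflate, all at temperatures at which the propargylic stereocentre is not deprotonated.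

Step 9
Reactants: 17 3-ethoxycyclobut-2-en-1-one
Product: 19 3-ethenylcyclobut-2-en-1-one, via 1-ethenyl-3-ethoxycyclobut-2-en-1-ol 18 (not isolated)
Conditions: CH2=CHMgBr, THF, −78 °C; then 1 M HCl, 0 °C
Reagents that add atoms: vinylmagnesium bromide, C=C[Mg]Br; water, O
Why: 1,2-Addition of the Grignard reagent to the vinylogous ester and acid hydrolysis with allylic transposition (Stork–Danheiser sequence) is the standard entry to 3-substituted cyclobutenones; the dienone is kept cold in dilute solution with BHT and used promptly.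

Step 10
Reactants: 16 siloxyalkyne of unit 2; 19 3-ethenylcyclobut-2-en-1-one
Product: 20 2-{(1S,2R)-1-[3,5-bis(benzyloxy)phenyl]-2-[4-(benzyloxy)phenyl]-2-(TBS-oxy)ethyl}-5-ethenyl-3-(TIPS-oxy)phenol
Conditions: PhMe, BHT, 80 °C (slow addition of 19)
Reagents that add atoms: none
Why: Danheiser benzannulation (4π opening of 19 to the vinylketene, regioselective (2+2) capture by the siloxyalkyne, 4π opening, 6π closure, tautomerisation) builds the resorcinol ring of unit 2 with C3′ between the two oxygens and the vinyl handle at C6′, leaving the stereocentres untouched.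

Step 11
Reactants: 20 resorcinol monosilyl ether
Product: 21 2-{(1S,2R)-1-[3,5-bis(benzyloxy)phenyl]-2-[4-(benzyloxy)phenyl]-2-hydroxyethyl}-5-ethenylbenzene-1,3-diol
Conditions: TBAF, AcOH, THF, 0 °C → rt
Reagents that add atoms: none
Why: Fluoride-mediated desilylation removes the aryl TIPS ether and the benzylic TBS ether, the acetic acid buffer keeping the medium from becoming strongly basic.

Step 12
Reactants: 21 triol
Product: 22 (2S,3S)-2-[4-(benzyloxy)phenyl]-3-[3,5-bis(benzyloxy)phenyl]-6-ethenyl-2,3-dihydro-1-benzofuran-4-ol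
Conditions: PPh3, DIAD, THF, 0 °C → rt
Reagents that add atoms: none
Why: Intramolecular Mitsunobu etherification, in which either of the two equivalent flanking phenols displaces the activated C2′ oxygen in a 5-exo-tet SN2 closure with inversion, turns the syn (1S,2R) carbinol into the trans (2S,3S) dihydrobenzofuran, which is also the thermodynamically preferred isomer should ionisation intervene.

Step 13
Reactants: 22 dihydrobenzofuranol
Product: 23 (2S,3S)-4-(benzyloxy)-2-[4-(benzyloxy)phenyl]-3-[3,5-bis(benzyloxy)phenyl]-6-ethenyl-2,3-dihydro-1-benzofuran (ArU–CH=CH2)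
Conditions: BnBr, K2CO3, DMF, rt
Reagents that add atoms: benzyl bromide, BrCc1ccccc1
Why: Williamson benzylation of the remaining C4′ phenol with a carbonate base gives the uniformly benzyl-protected unit 2.

Step 14
Reactants: 23 ArU–CH=CH2
Product: 25 2-ArU-ethan-1-ol, via B-alkyl-9-BBN adduct 24 (not isolated)
Conditions: 9-BBN, THF, 0 °C → rt; then NaOH, H2O2, 0 °C
Reagents that add atoms: hydrogen peroxide, OO
Why: Anti-Markovnikov hydroboration of the styrene with 9-BBN and alkaline peroxide oxidation of the alkylborane should give the primary 2-arylethanol regioselectively.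

Step 15
Reactants: 25 2-ArU-ethan-1-ol
Product: 27 ArU-acetic acid, via arylacetaldehyde 26 (not isolated)
Conditions: TEMPO (cat.), PhI(OAc)2, MeCN–H2O, rt
Reagents that add atoms: water, O
Why: TEMPO-catalysed oxidation with the hypervalent iodine co-oxidant in aqueous acetonitrile takes the primary alcohol through the aldehyde hydrate to the acid, conditions to which benzyl ethers and the dihydrobenzofuran are inert.

Step 16
Reactants: 27 ArU-acetic acid; 4 (R)-4-benzyl-1,3-oxazolidin-2-one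
Product: 29 (R)-4-benzyl-3-(ArU-acetyl)-1,3-oxazolidin-2-one, via mixed pivalic anhydride 28 (not isolated)
Conditions: PivCl, Et3N, THF, −20 °C; then 4, LiCl, rt
Reagents that add atoms: none
Why: Same mixed-anhydride N-acylation as in step 2; the dihydrobenzofuran stereocentres are not enolisable and are unaffected.

Step 17
Reactants: 29 N-acyl oxazolidinone of unit 2; 7 4-(benzyloxy)benzaldehyde
Product: 31 (R)-4-benzyl-3-{(2R,3R)-2-ArU-3-[4-(benzyloxy)phenyl]-3-hydroxypropanoyl}-1,3-oxazolidin-2-one, via dibutylboron Z-enolate 30 (not isolated)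
Conditions: Bu2BOTf, i-Pr2NEt, CH2Cl2, −78 → 0 °C; then 7, −78 → 0 °C; H2O2, MeOH, pH 7 buffer
Reagents that add atoms: none
Why: Evans syn-aldol reaction as in step 3, in which the auxiliary and not the distant unit 2 stereocentres controls the enolate face, so the future C3 and C2 are set as the (2R,3R) syn pair.

Step 18
Reactants: 31 syn-aldol adduct
Product: 32 (R)-4-benzyl-3-{(2R,3R)-2-ArU-3-[4-(benzyloxy)phenyl]-3-(TBS-oxy)propanoyl}-1,3-oxazolidin-2-one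
Conditions: TBSOTf, 2,6-lutidine, CH2Cl2, −78 → 0 °C
Reagents that add atoms: tert-butyldimethylsilyl triflate, CC(C)(C)[Si](C)(C)OS(=O)(=O)C(F)(F)F
Why: Low-temperature silylation with the silyl triflate and a hindered base protects the carbinol without ionising the cyclic benzylic ether of unit 2.

Step 19
Reactants: 32 silylated aldol adduct
Product: 33 (2S,3R)-2-ArU-3-[4-(benzyloxy)phenyl]-3-(TBS-oxy)propan-1-ol
Conditions: LiBH4, MeOH (1 equiv), THF, 0 °C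
Reagents that add atoms: none
Why: Reductive removal of the auxiliary with LiBH4 as in step 5 gives the primary alcohol and returns the oxazolidinone.

Step 20
Reactants: 33 primary alcohol
Product: 34 (2R,3R)-2-ArU-3-[4-(benzyloxy)phenyl]-3-(TBS-oxy)propanal
Conditions: Dess–Martin periodinane, NaHCO3, CH2Cl2, 0 °C
Reagents that add atoms: none
Why: Buffered Dess–Martin oxidation as in step 6 gives the configurationally labile α-aryl aldehyde, which is carried on without storage.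

Step 21
Reactants: 34 aldehyde
Product: 35 tert-butyl{[(1R,2R)-2-ArU-1-[4-(benzyloxy)phenyl]-4,4-dibromobut-3-en-1-yl]oxy}dimethylsilane
Conditions: CBr4, PPh3, Zn, CH2Cl2, rt; then 34, 0 °C
Reagents that add atoms: carbon tetrabromide, BrC(Br)(Br)Br
Why: Corey–Fuchs dibromo-olefination as in step 7, under neutral conditions that should preserve the α-stereocentre.

Step 22
Reactants: 35 dibromo-olefin
Product: 38 tert-butyl{[(1R,2S)-2-ArU-1-[4-(benzyloxy)phenyl]-4-(TIPS-oxy)but-3-yn-1-yl]oxy}dimethylsilane, via lithium acetylide 36 (not isolated), via lithium ynolate 37 (not isolated)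
Conditions: n-BuLi (2.1 equiv), THF, −78 °C; LiOOt-Bu (from t-BuOOH, LiN(SiMe3)2), −78 → 0 °C; TIPSOTf, −78 °C
Reagents that add atoms: lithium tert-butyl peroxide, [Li]OOC(C)(C)C; triisopropylsilyl triflate, CC(C)[Si](C(C)C)(C(C)C)OS(=O)(=O)C(F)(F)F
Why: Corey–Fuchs alkyne formation, acetylide-to-ynolate oxidation and O-silylation exactly as in step 8 on a substrate with the same local environment give the siloxyalkyne whose propargylic carbon is C3.

Step 23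
Reactants: 39 (E)-4-(benzyloxy)cinnamic acid
Product: 40 1-(benzyloxy)-4-[(E)-2-bromoethenyl]benzene
Conditions: NBS, LiOAc (cat.), MeCN–H2O, rt
Reagents that add atoms: N-bromosuccinimide, O=C1CCC(=O)N1Br
Why: Catalytic Hunsdiecker-type bromodecarboxylation of an electron-rich cinnamic acid (bromonium formation, then decarboxylative elimination) should give the E-bromostyrene.

Step 24
Reactants: 40 E-bromostyrene; 17 3-ethoxycyclobut-2-en-1-one
Product: 43 3-{(E)-2-[4-(benzyloxy)phenyl]ethenyl}cyclobut-2-en-1-one, via (E)-styryllithium 41 (not isolated), via 3-ethoxy-1-styrylcyclobutenol 42 (not isolated)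
Conditions: t-BuLi (2 equiv), Et2O, −78 °C; then 17, THF, −78 °C; then 1 M HCl, 0 °C
Reagents that add atoms: water, O
Why: Bromine–lithium exchange with retention of the E geometry, 1,2-addition to the vinylogous ester and acid hydrolysis with transposition (Stork–Danheiser sequence) give the 3-alkenylcyclobutenone.

Step 25
Reactants: 38 tert-butyl{[(1R,2S)-2-ArU-1-[4-(benzyloxy)phenyl]-4-(TIPS-oxy)but-3-yn-1-yl]oxy}dimethylsilane; 43 3-{(E)-2-[4-(benzyloxy)phenyl]ethenyl}cyclobut-2-en-1-one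
Product: 44 2-{(1S,2R)-1-ArU-2-[4-(benzyloxy)phenyl]-2-(TBS-oxy)ethyl}-5-{(E)-2-[4-(benzyloxy)phenyl]ethenyl}-3-(TIPS-oxy)phenol
Conditions: PhMe, BHT, 80 → 110 °C (slow addition of 43)
Reagents that add atoms: none
Why: Heating opens 43 by 4π electrocyclic cleavage to a styryl-substituted vinylketene, whose C=C adds to the electron-rich alkyne of 38 in a (2+2) cycloaddition: the unoxygenated alkyne carbon, which bears C3, bonds to the ketene carbonyl carbon (C3a–C7a) and the oxygenated alkyne carbon bonds to the ketene α-carbon (C4–C5). The new 4-alkenylcyclobutenone opens again (4π) to a dienylketene, a 6π electrocyclisation closes the benzene ring of unit 1 at C7–C7a, and tautomerisation gives the C7a phenol with the C4 oxygen still silylated. This is the Danheiser benzannulation of a 3-substituted cyclobutenone with a triisopropylsiloxyalkyne, a known route to resorcinol monosilyl ethers substituted between the two oxygens. No stereocentre is formed, and C2, C3, C2′ and C3′ lie outside the reacting π systems of this neutral thermal cascade and are carried through. The only selectivity needed is regiochemical and is fixed by the polarisation of the siloxyalkyne, so C3 ends between the two oxygens and the styryl group at C6. Slow addition of 43 keeps the ketene dilute so that the alkyne, not a second ketene or the product phenol, captures it.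

Step 26
Reactants: 44 resorcinol monosilyl ether of unit 1
Product: 45 2-{(1S,2R)-1-ArU-2-[4-(benzyloxy)phenyl]-2-hydroxyethyl}-5-{(E)-2-[4-(benzyloxy)phenyl]ethenyl}benzene-1,3-diol
Conditions: TBAF, AcOH, THF, 0 °C → rt
Reagents that add atoms: none
Why: Buffered fluoride desilylation frees the C4 phenol and the C2 carbinol as in step 11 and leaves the benzyl ethers and the stilbene alone.

Step 27
Reactants: 45 triol
Product: 46 (2S,3S)-3-ArU-2-[4-(benzyloxy)phenyl]-6-{(E)-2-[4-(benzyloxy)phenyl]ethenyl}-2,3-dihydro-1-benzofuran-4-ol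
Conditions: PPh3, DIAD, THF, 0 °C → rt
Reagents that add atoms: none
Why: Intramolecular Mitsunobu etherification, in which the C2 oxyphosphonium ion is displaced with inversion by either flanking phenol (5-exo-tet), converts the syn (1S,2R) array into the trans (2S,3S) dihydrobenzofuran of unit 1 and leaves the other phenol as the free C4 hydroxyl.

Step 28
Reactants: 46 hexabenzyl ether
Product: 47 (2S,3S)-3-[(2S,3S)-3-(3,5-dihydroxyphenyl)-4-hydroxy-2-(4-hydroxyphenyl)-2,3-dihydro-1-benzofuran-6-yl]-2-(4-hydroxyphenyl)-6-[(E)-2-(4-hydroxyphenyl)ethenyl]-2,3-dihydro-1-benzofuran-4-ol (target)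
Conditions: BCl3, C6HMe5, CH2Cl2, −78 °C; MeOH quench
Reagents that add atoms: none
Why: Lewis-acid debenzylation with BCl3 at −78 °C, with pentamethylbenzene as a non-basic benzyl cation scavenger, cleaves all six aryl benzyl ethers without hydrogenation, so the stilbene, the benzylic C2–O bonds and the four stereocentres are expected to survive.

Compound list
1 | methyl 3,5-dihydroxyphenylacetate | COC(=O)Cc1cc(O)cc(O)c1 | starting material
2 | methyl 3,5-bis(benzyloxy)phenylacetate | COC(=O)Cc1cc(OCc2ccccc2)cc(OCc2ccccc2)c1 | intermediate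
3 | 3,5-bis(benzyloxy)phenylacetic acid | OC(=O)Cc1cc(OCc2ccccc2)cc(OCc2ccccc2)c1 | intermediate
4 | (R)-4-benzyl-1,3-oxazolidin-2-one | O=C1N[C@H](Cc2ccccc2)CO1 | starting material
5 | [3,5-bis(benzyloxy)phenyl]acetic pivalic anhydride | CC(C)(C)C(=O)OC(=O)Cc1cc(OCc2ccccc2)cc(OCc2ccccc2)c1 | intermediate
6 | (R)-4-benzyl-3-{[3,5-bis(benzyloxy)phenyl]acetyl}-1,3-oxazolidin-2-one | O=C(Cc1cc(OCc2ccccc2)cc(OCc2ccccc2)c1)N1[C@H](Cc2ccccc2)COC1=O | intermediate
7 | 4-(benzyloxy)benzaldehyde | O=Cc1ccc(OCc2ccccc2)cc1 | starting material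
8 | dibutylboron Z-enolate of 6 | CCCCB(CCCC)O/C(=C\c1cc(OCc2ccccc2)cc(OCc2ccccc2)c1)N1[C@H](Cc2ccccc2)COC1=O | intermediate
9 | (R)-4-benzyl-3-{(2R,3R)-2-[3,5-bis(benzyloxy)phenyl]-3-[4-(benzyloxy)phenyl]-3-hydroxypropanoyl}-1,3-oxazolidin-2-one | O=C(N1[C@H](Cc2ccccc2)COC1=O)[C@H](c1cc(OCc2ccccc2)cc(OCc2ccccc2)c1)[C@@H](O)c1ccc(OCc2ccccc2)cc1 | intermediate
10 | TBS ether of 9 | O=C(N1[C@H](Cc2ccccc2)COC1=O)[C@H](c1cc(OCc2ccccc2)cc(OCc2ccccc2)c1)[C@@H](O[Si](C)(C)C(C)(C)C)c1ccc(OCc2ccccc2)cc1 | intermediate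
11 | (2S,3R)-2-[3,5-bis(benzyloxy)phenyl]-3-[4-(benzyloxy)phenyl]-3-(TBS-oxy)propan-1-ol | OC[C@H](c1cc(OCc2ccccc2)cc(OCc2ccccc2)c1)[C@@H](O[Si](C)(C)C(C)(C)C)c1ccc(OCc2ccccc2)cc1 | intermediate
12 | (2R,3R)-2-[3,5-bis(benzyloxy)phenyl]-3-[4-(benzyloxy)phenyl]-3-(TBS-oxy)propanal | O=C[C@H](c1cc(OCc2ccccc2)cc(OCc2ccccc2)c1)[C@@H](O[Si](C)(C)C(C)(C)C)c1ccc(OCc2ccccc2)cc1 | intermediate
13 | tert-butyl{[(1R,2R)-2-[3,5-bis(benzyloxy)phenyl]-1-[4-(benzyloxy)phenyl]-4,4-dibromobut-3-en-1-yl]oxy}dimethylsilane | BrC(Br)=C[C@H](c1cc(OCc2ccccc2)cc(OCc2ccccc2)c1)[C@@H](O[Si](C)(C)C(C)(C)C)c1ccc(OCc2ccccc2)cc1 | intermediate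
14 | lithium acetylide from 13 | [Li]C#C[C@H](c1cc(OCc2ccccc2)cc(OCc2ccccc2)c1)[C@@H](O[Si](C)(C)C(C)(C)C)c1ccc(OCc2ccccc2)cc1 | intermediate
15 | lithium ynolate from 14 | [Li]OC#C[C@H](c1cc(OCc2ccccc2)cc(OCc2ccccc2)c1)[C@@H](O[Si](C)(C)C(C)(C)C)c1ccc(OCc2ccccc2)cc1 | intermediate
16 | tert-butyl{[(1R,2S)-2-[3,5-bis(benzyloxy)phenyl]-1-[4-(benzyloxy)phenyl]-4-(TIPS-oxy)but-3-yn-1-yl]oxy}dimethylsilane | CC(C)[Si](C(C)C)(C(C)C)OC#C[C@H](c1cc(OCc2ccccc2)cc(OCc2ccccc2)c1)[C@@H](O[Si](C)(C)C(C)(C)C)c1ccc(OCc2ccccc2)cc1 | intermediate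
17 | 3-ethoxycyclobut-2-en-1-one | CCOC1=CC(=O)C1 | starting material
18 | 1-ethenyl-3-ethoxycyclobut-2-en-1-ol (formed as its magnesium alkoxide) | CCOC1=CC(O)(C=C)C1 | intermediate
19 | 3-ethenylcyclobut-2-en-1-one | C=CC1=CC(=O)C1 | intermediate
20 | 2-{(1S,2R)-1-[3,5-bis(benzyloxy)phenyl]-2-[4-(benzyloxy)phenyl]-2-(TBS-oxy)ethyl}-5-ethenyl-3-(TIPS-oxy)phenol | C=Cc1cc(O)c([C@H](c2cc(OCc3ccccc3)cc(OCc3ccccc3)c2)[C@@H](O[Si](C)(C)C(C)(C)C)c2ccc(OCc3ccccc3)cc2)c(O[Si](C(C)C)(C(C)C)C(C)C)c1 | intermediate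
21 | 2-{(1S,2R)-1-[3,5-bis(benzyloxy)phenyl]-2-[4-(benzyloxy)phenyl]-2-hydroxyethyl}-5-ethenylbenzene-1,3-diol | C=Cc1cc(O)c([C@H](c2cc(OCc3ccccc3)cc(OCc3ccccc3)c2)[C@@H](O)c2ccc(OCc3ccccc3)cc2)c(O)c1 | intermediate
22 | (2S,3S)-2-[4-(benzyloxy)phenyl]-3-[3,5-bis(benzyloxy)phenyl]-6-ethenyl-2,3-dihydro-1-benzofuran-4-ol | C=Cc1cc(O)c2c(c1)O[C@H](c1ccc(OCc3ccccc3)cc1)[C@H]2c1cc(OCc2ccccc2)cc(OCc2ccccc2)c1 | intermediate
23 | (2S,3S)-4-(benzyloxy)-2-[4-(benzyloxy)phenyl]-3-[3,5-bis(benzyloxy)phenyl]-6-ethenyl-2,3-dihydro-1-benzofuran | C=Cc1cc(OCc2ccccc2)c2c(c1)O[C@H](c1ccc(OCc3ccccc3)cc1)[C@H]2c1cc(OCc2ccccc2)cc(OCc2ccccc2)c1 | intermediate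
24 | 9-(2-ArU-ethyl)-9-borabicyclo[3.3.1]nonane | B1(CCc2cc(OCc3ccccc3)c3c(c2)O[C@H](c2ccc(OCc4ccccc4)cc2)[C@H]3c2cc(OCc3ccccc3)cc(OCc3ccccc3)c2)C2CCCC1CCC2 | intermediate
25 | 2-ArU-ethan-1-ol | OCCc1cc(OCc2ccccc2)c2c(c1)O[C@H](c1ccc(OCc3ccccc3)cc1)[C@H]2c1cc(OCc2ccccc2)cc(OCc2ccccc2)c1 | intermediate
26 | ArU-acetaldehyde | O=CCc1cc(OCc2ccccc2)c2c(c1)O[C@H](c1ccc(OCc3ccccc3)cc1)[C@H]2c1cc(OCc2ccccc2)cc(OCc2ccccc2)c1 | intermediate
27 | ArU-acetic acid | OC(=O)Cc1cc(OCc2ccccc2)c2c(c1)O[C@H](c1ccc(OCc3ccccc3)cc1)[C@H]2c1cc(OCc2ccccc2)cc(OCc2ccccc2)c1 | intermediate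
28 | ArU-acetic pivalic anhydride | CC(C)(C)C(=O)OC(=O)Cc1cc(OCc2ccccc2)c2c(c1)O[C@H](c1ccc(OCc3ccccc3)cc1)[C@H]2c1cc(OCc2ccccc2)cc(OCc2ccccc2)c1 | intermediate
29 | (R)-4-benzyl-3-(ArU-acetyl)-1,3-oxazolidin-2-one | O=C(Cc1cc(OCc2ccccc2)c2c(c1)O[C@H](c1ccc(OCc3ccccc3)cc1)[C@H]2c1cc(OCc2ccccc2)cc(OCc2ccccc2)c1)N1[C@H](Cc2ccccc2)COC1=O | intermediate
30 | dibutylboron Z-enolate of 29 | CCCCB(CCCC)O/C(=C\c1cc(OCc2ccccc2)c2c(c1)O[C@H](c1ccc(OCc3ccccc3)cc1)[C@H]2c1cc(OCc2ccccc2)cc(OCc2ccccc2)c1)N1[C@H](Cc2ccccc2)COC1=O | intermediate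
31 | (R)-4-benzyl-3-{(2R,3R)-2-ArU-3-[4-(benzyloxy)phenyl]-3-hydroxypropanoyl}-1,3-oxazolidin-2-one | O=C(N1[C@H](Cc2ccccc2)COC1=O)[C@H](c1cc(OCc2ccccc2)c2c(c1)O[C@H](c1ccc(OCc3ccccc3)cc1)[C@H]2c1cc(OCc2ccccc2)cc(OCc2ccccc2)c1)[C@@H](O)c1ccc(OCc2ccccc2)cc1 | intermediate
32 | TBS ether of 31 | O=C(N1[C@H](Cc2ccccc2)COC1=O)[C@H](c1cc(OCc2ccccc2)c2c(c1)O[C@H](c1ccc(OCc3ccccc3)cc1)[C@H]2c1cc(OCc2ccccc2)cc(OCc2ccccc2)c1)[C@@H](O[Si](C)(C)C(C)(C)C)c1ccc(OCc2ccccc2)cc1 | intermediate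
33 | (2S,3R)-2-ArU-3-[4-(benzyloxy)phenyl]-3-(TBS-oxy)propan-1-ol | OC[C@H](c1cc(OCc2ccccc2)c2c(c1)O[C@H](c1ccc(OCc3ccccc3)cc1)[C@H]2c1cc(OCc2ccccc2)cc(OCc2ccccc2)c1)[C@@H](O[Si](C)(C)C(C)(C)C)c1ccc(OCc2ccccc2)cc1 | intermediate
34 | (2R,3R)-2-ArU-3-[4-(benzyloxy)phenyl]-3-(TBS-oxy)propanal | O=C[C@H](c1cc(OCc2ccccc2)c2c(c1)O[C@H](c1ccc(OCc3ccccc3)cc1)[C@H]2c1cc(OCc2ccccc2)cc(OCc2ccccc2)c1)[C@@H](O[Si](C)(C)C(C)(C)C)c1ccc(OCc2ccccc2)cc1 | intermediate
35 | tert-butyl{[(1R,2R)-2-ArU-1-[4-(benzyloxy)phenyl]-4,4-dibromobut-3-en-1-yl]oxy}dimethylsilane | BrC(Br)=C[C@H](c1cc(OCc2ccccc2)c2c(c1)O[C@H](c1ccc(OCc3ccccc3)cc1)[C@H]2c1cc(OCc2ccccc2)cc(OCc2ccccc2)c1)[C@@H](O[Si](C)(C)C(C)(C)C)c1ccc(OCc2ccccc2)cc1 | intermediate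
36 | lithium acetylide from 35 | [Li]C#C[C@H](c1cc(OCc2ccccc2)c2c(c1)O[C@H](c1ccc(OCc3ccccc3)cc1)[C@H]2c1cc(OCc2ccccc2)cc(OCc2ccccc2)c1)[C@@H](O[Si](C)(C)C(C)(C)C)c1ccc(OCc2ccccc2)cc1 | intermediate
37 | lithium ynolate from 36 | [Li]OC#C[C@H](c1cc(OCc2ccccc2)c2c(c1)O[C@H](c1ccc(OCc3ccccc3)cc1)[C@H]2c1cc(OCc2ccccc2)cc(OCc2ccccc2)c1)[C@@H](O[Si](C)(C)C(C)(C)C)c1ccc(OCc2ccccc2)cc1 | intermediate
38 | tert-butyl{[(1R,2S)-2-ArU-1-[4-(benzyloxy)phenyl]-4-(TIPS-oxy)but-3-yn-1-yl]oxy}dimethylsilane | CC(C)[Si](C(C)C)(C(C)C)OC#C[C@H](c1cc(OCc2ccccc2)c2c(c1)O[C@H](c1ccc(OCc3ccccc3)cc1)[C@H]2c1cc(OCc2ccccc2)cc(OCc2ccccc2)c1)[C@@H](O[Si](C)(C)C(C)(C)C)c1ccc(OCc2ccccc2)cc1 | intermediate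
39 | (E)-4-(benzyloxy)cinnamic acid | OC(=O)/C=C/c1ccc(OCc2ccccc2)cc1 | starting material
40 | 1-(benzyloxy)-4-[(E)-2-bromoethenyl]benzene | Br/C=C/c1ccc(OCc2ccccc2)cc1 | intermediate
41 | (E)-2-[4-(benzyloxy)phenyl]ethenyllithium | [Li]/C=C/c1ccc(OCc2ccccc2)cc1 | intermediate
42 | 1-{(E)-2-[4-(benzyloxy)phenyl]ethenyl}-3-ethoxycyclobut-2-en-1-ol (formed as its lithium alkoxide) | CCOC1=CC(O)(/C=C/c2ccc(OCc3ccccc3)cc2)C1 | intermediate
43 | 3-{(E)-2-[4-(benzyloxy)phenyl]ethenyl}cyclobut-2-en-1-one | O=C1CC(/C=C/c2ccc(OCc3ccccc3)cc2)=C1 | intermediate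
44 | 2-{(1S,2R)-1-ArU-2-[4-(benzyloxy)phenyl]-2-(TBS-oxy)ethyl}-5-{(E)-2-[4-(benzyloxy)phenyl]ethenyl}-3-(TIPS-oxy)phenol | C(c1ccccc1)Oc1ccc(/C=C/c2cc(O)c([C@H](c3cc(OCc4ccccc4)c4c(c3)O[C@H](c3ccc(OCc5ccccc5)cc3)[C@H]4c3cc(OCc4ccccc4)cc(OCc4ccccc4)c3)[C@@H](O[Si](C)(C)C(C)(C)C)c3ccc(OCc4ccccc4)cc3)c(O[Si](C(C)C)(C(C)C)C(C)C)c2)cc1 | intermediate
45 | 2-{(1S,2R)-1-ArU-2-[4-(benzyloxy)phenyl]-2-hydroxyethyl}-5-{(E)-2-[4-(benzyloxy)phenyl]ethenyl}benzene-1,3-diol | C(c1ccccc1)Oc1ccc(/C=C/c2cc(O)c([C@H](c3cc(OCc4ccccc4)c4c(c3)O[C@H](c3ccc(OCc5ccccc5)cc3)[C@H]4c3cc(OCc4ccccc4)cc(OCc4ccccc4)c3)[C@@H](O)c3ccc(OCc4ccccc4)cc3)c(O)c2)cc1 | intermediate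
46 | (2S,3S)-3-ArU-2-[4-(benzyloxy)phenyl]-6-{(E)-2-[4-(benzyloxy)phenyl]ethenyl}-2,3-dihydro-1-benzofuran-4-ol | C(c1ccccc1)Oc1ccc(/C=C/c2cc(O)c3c(c2)O[C@H](c2ccc(OCc4ccccc4)cc2)[C@H]3c2cc(OCc3ccccc3)c3c(c2)O[C@H](c2ccc(OCc4ccccc4)cc2)[C@H]3c2cc(OCc3ccccc3)cc(OCc3ccccc3)c2)cc1 | intermediate
47 | (2S,3S)-3-[(2S,3S)-3-(3,5-dihydroxyphenyl)-4-hydroxy-2-(4-hydroxyphenyl)-2,3-dihydro-1-benzofuran-6-yl]-2-(4-hydroxyphenyl)-6-[(E)-2-(4-hydroxyphenyl)ethenyl]-2,3-dihydro-1-benzofuran-4-ol | Oc1ccc(/C=C/c2cc(O)c3c(c2)O[C@H](c2ccc(O)cc2)[C@H]3c2cc(O)c3c(c2)O[C@H](c2ccc(O)cc2)[C@H]3c2cc(O)cc(O)c2)cc1 | target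

Total step count: 28.
Longest linear sequence: 25 steps (steps 1–8, 10–22 and 25–28); step 9 and steps 23–24 are side branches that supply the two cyclobutenones.

Steps most likely to fail

1. Step 25 (key benzannulation). The vinylketene from 43 is an extended, cross-conjugated polyene. It may oligomerise, or acylate the product phenol, faster than the congested alkyne carbon of 38 captures it, and prolonged heating would then erode the siloxyalkyne. The fallback keeps the ring construction but uses the smallest alkenyl ketene and attaches the stilbene aryl group afterwards. It sets out from 38 and the already available cyclobutenone 19. Heating them in toluene at 80 °C, the same local situation as step 10, should give 2-{(1S,2R)-1-ArU-2-[4-(benzyloxy)phenyl]-2-(TBS-oxy)ethyl}-5-ethenyl-3-(TIPS-oxy)phenol F7. TBAF with AcOH should then give the triol 2-{(1S,2R)-1-ArU-2-[4-(benzyloxy)phenyl]-2-hydroxyethyl}-5-ethenylbenzene-1,3-diol F8. PPh3 and DIAD should close it to (2S,3S)-3-ArU-2-[4-(benzyloxy)phenyl]-6-ethenyl-2,3-dihydro-1-benzofuran-4-ol F9. A Mizoroki–Heck coupling of F9 with 1-(benzyloxy)-4-iodobenzene (Pd(OAc)2, P(o-tol)3, Et3N, DMF, 90 °C) should form the E-stilbene and return to the route at 46.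

2. Step 10 (first benzannulation). The small, volatile dienone 19 and its vinylketene may polymerise before the alkyne captures them, and the styrene product may oligomerise on heating. The fallback replaces the conjugated handle by a non-conjugated one and reaches the acid by oxidative cleavage. It sets out from 16 and 17. CH2=CHCH2MgBr adds to 17 to give 3-ethoxy-1-(prop-2-en-1-yl)cyclobut-2-en-1-ol F1, and acid hydrolysis gives 3-(prop-2-en-1-yl)cyclobut-2-en-1-one F2. Benzannulation of F2 with 16 in toluene at 80 °C should give 2-{(1S,2R)-1-[3,5-bis(benzyloxy)phenyl]-2-[4-(benzyloxy)phenyl]-2-(TBS-oxy)ethyl}-5-(prop-2-en-1-yl)-3-(TIPS-oxy)phenol F3. TBAF with AcOH gives the triol 2-{(1S,2R)-1-[3,5-bis(benzyloxy)phenyl]-2-[4-(benzyloxy)phenyl]-2-hydroxyethyl}-5-(prop-2-en-1-yl)benzene-1,3-diol F4. Mitsunobu closure gives (2S,3S)-2-[4-(benzyloxy)phenyl]-3-[3,5-bis(benzyloxy)phenyl]-6-(prop-2-en-1-yl)-2,3-dihydro-1-benzofuran-4-ol F5. Benzylation (BnBr, K2CO3) gives (2S,3S)-4-(benzyloxy)-2-[4-(benzyloxy)phenyl]-3-[3,5-bis(benzyloxy)phenyl]-6-(prop-2-en-1-yl)-2,3-dihydro-1-benzofuran F6. Johnson–Lemieux cleavage (OsO4 cat., NaIO4, 2,6-lutidine, dioxane–H2O) should give aldehyde 26, and Pinnick oxidation (NaClO2, NaH2PO4, 2-methylbut-2-ene) comes back to the route at acid 27.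

3. Step 22 (late siloxyalkyne formation). Oxygen transfer to the congested acetylide 36 may be slow. That would leave time for deprotonation at the doubly activated C3–H (allene formation, epimerisation, β-elimination of silanolate) or for C-silylation of the ynolate. The fallback reaches the same ynolate without an acetylide, by Kowalski ester homologation, and sets out from 32. LiOH and H2O2 should cleave the auxiliary to (2R,3R)-2-ArU-3-[4-(benzyloxy)phenyl]-3-(TBS-oxy)propanoic acid F10. TMSCHN2 gives methyl (2R,3R)-2-ArU-3-[4-(benzyloxy)phenyl]-3-(TBS-oxy)propanoate F11. LiCHBr2 (from CH2Br2 and lithium 2,2,6,6-tetramethylpiperidide, −78 °C), then LiN(SiMe3)2, gives the lithium enolate of the dibromomethyl ketone, lithium (3R,4R)-3-ArU-4-[4-(benzyloxy)phenyl]-1,1-dibromo-4-(TBS-oxy)but-1-en-2-olate F12. n-BuLi then triggers bromine–lithium exchange and a 1,2-shift with retention at C3 to ynolate 37, and TIPSCl returns to the route at 38.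

Further compounds
F1 | step 10 | 3-ethoxy-1-(prop-2-en-1-yl)cyclobut-2-en-1-ol | CCOC1=CC(O)(CC=C)C1
F2 | step 10 | 3-(prop-2-en-1-yl)cyclobut-2-en-1-one | C=CCC1=CC(=O)C1
F3 | step 10 | 2-{(1S,2R)-1-[3,5-bis(benzyloxy)phenyl]-2-[4-(benzyloxy)phenyl]-2-(TBS-oxy)ethyl}-5-(prop-2-en-1-yl)-3-(TIPS-oxy)phenol | C=CCc1cc(O)c([C@H](c2cc(OCc3ccccc3)cc(OCc3ccccc3)c2)[C@@H](O[Si](C)(C)C(C)(C)C)c2ccc(OCc3ccccc3)cc2)c(O[Si](C(C)C)(C(C)C)C(C)C)c1
F4 | step 10 | 2-{(1S,2R)-1-[3,5-bis(benzyloxy)phenyl]-2-[4-(benzyloxy)phenyl]-2-hydroxyethyl}-5-(prop-2-en-1-yl)benzene-1,3-diol | C=CCc1cc(O)c([C@H](c2cc(OCc3ccccc3)cc(OCc3ccccc3)c2)[C@@H](O)c2ccc(OCc3ccccc3)cc2)c(O)c1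
F5 | step 10 | (2S,3S)-2-[4-(benzyloxy)phenyl]-3-[3,5-bis(benzyloxy)phenyl]-6-(prop-2-en-1-yl)-2,3-dihydro-1-benzofuran-4-ol | C=CCc1cc(O)c2c(c1)O[C@H](c1ccc(OCc3ccccc3)cc1)[C@H]2c1cc(OCc2ccccc2)cc(OCc2ccccc2)c1
F6 | step 10 | (2S,3S)-4-(benzyloxy)-2-[4-(benzyloxy)phenyl]-3-[3,5-bis(benzyloxy)phenyl]-6-(prop-2-en-1-yl)-2,3-dihydro-1-benzofuran | C=CCc1cc(OCc2ccccc2)c2c(c1)O[C@H](c1ccc(OCc3ccccc3)cc1)[C@H]2c1cc(OCc2ccccc2)cc(OCc2ccccc2)c1
F7 | step 25 | 2-{(1S,2R)-1-ArU-2-[4-(benzyloxy)phenyl]-2-(TBS-oxy)ethyl}-5-ethenyl-3-(TIPS-oxy)phenol | C=Cc1cc(O)c([C@H](c2cc(OCc3ccccc3)c3c(c2)O[C@H](c2ccc(OCc4ccccc4)cc2)[C@H]3c2cc(OCc3ccccc3)cc(OCc3ccccc3)c2)[C@@H](O[Si](C)(C)C(C)(C)C)c2ccc(OCc3ccccc3)cc2)c(O[Si](C(C)C)(C(C)C)C(C)C)c1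
F8 | step 25 | 2-{(1S,2R)-1-ArU-2-[4-(benzyloxy)phenyl]-2-hydroxyethyl}-5-ethenylbenzene-1,3-diol | C=Cc1cc(O)c([C@H](c2cc(OCc3ccccc3)c3c(c2)O[C@H](c2ccc(OCc4ccccc4)cc2)[C@H]3c2cc(OCc3ccccc3)cc(OCc3ccccc3)c2)[C@@H](O)c2ccc(OCc3ccccc3)cc2)c(O)c1
F9 | step 25 | (2S,3S)-3-ArU-2-[4-(benzyloxy)phenyl]-6-ethenyl-2,3-dihydro-1-benzofuran-4-ol | C=Cc1cc(O)c2c(c1)O[C@H](c1ccc(OCc3ccccc3)cc1)[C@H]2c1cc(OCc2ccccc2)c2c(c1)O[C@H](c1ccc(OCc3ccccc3)cc1)[C@H]2c1cc(OCc2ccccc2)cc(OCc2ccccc2)c1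
F10 | step 22 | (2R,3R)-2-ArU-3-[4-(benzyloxy)phenyl]-3-(TBS-oxy)propanoic acid | OC(=O)[C@H](c1cc(OCc2ccccc2)c2c(c1)O[C@H](c1ccc(OCc3ccccc3)cc1)[C@H]2c1cc(OCc2ccccc2)cc(OCc2ccccc2)c1)[C@@H](O[Si](C)(C)C(C)(C)C)c1ccc(OCc2ccccc2)cc1
F11 | step 22 | methyl (2R,3R)-2-ArU-3-[4-(benzyloxy)phenyl]-3-(TBS-oxy)propanoate | COC(=O)[C@H](c1cc(OCc2ccccc2)c2c(c1)O[C@H](c1ccc(OCc3ccccc3)cc1)[C@H]2c1cc(OCc2ccccc2)cc(OCc2ccccc2)c1)[C@@H](O[Si](C)(C)C(C)(C)C)c1ccc(OCc2ccccc2)cc1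
F12 | step 22 | lithium (3R,4R)-3-ArU-4-[4-(benzyloxy)phenyl]-1,1-dibromo-4-(TBS-oxy)but-1-en-2-olate | [Li]OC(=C(Br)Br)[C@H](c1cc(OCc2ccccc2)c2c(c1)O[C@H](c1ccc(OCc3ccccc3)cc1)[C@H]2c1cc(OCc2ccccc2)cc(OCc2ccccc2)c1)[C@@H](O[Si](C)(C)C(C)(C)C)c1ccc(OCc2ccccc2)cc1
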